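**Plan**

- Retrosynthesis: the two MOM ethers come off last. Ring D is cut at the C2′–O aryl ether bond (side-chain alkoxide onto a 2′-fluoride). Ring C is then cut at O1–C2 and C3–C4 into a salicylaldehyde and an aryl alkyl alkyne.
- Enabling feature: the C2=C3 bond of ring C carries ring B on C2 and the side-chain CH2 on C3, which is the pattern of an aryl alkyl alkyne. C4, C4a, C8a and O1 are the formyl carbon, two ring carbons and the phenol oxygen of a ring A 2-hydroxybenzaldehyde.
- Forward order: ring E is fused to ring A first (O-propargylation, mono-MOM protection, Claisen/oxa-6π). Ring B is joined to the chiral diol chain by Sonogashira coupling. Ring C arises in the rhodium annulation, ring D closes by SNAr, and both MOM groups are then removed.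
- Stereochemistry: the single stereocentre (R) is C2 of methyl (R)-glycidate. Its C–O bond is never broken (epoxide opened at CH2, Grignard at the ester, SNAr at the arene).

Key step: step 8

Assumption: flavone numbering is used (O1, C2–C4, C4a, C5–C8, C8a; ring B primed); ring E is the dimethylpyran on C7/C8 and ring D the oxepine through the 2′-oxygen; with O > C(CH3)2OH > CH2 > H the stereocentre of the target is R.

**Route**

Step 1
Reactants: 1 2,4,6-trihydroxybenzaldehyde; 2 3-chloro-3-methylbut-1-yne
Product: 3 2,6-dihydroxy-4-[(2-methylbut-3-yn-2-yl)oxy]benzaldehyde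
Conditions: K2CO3 (1.1 equiv), KI, CuI (5 mol %), acetone, 50 °C
Reagents that add atoms: none
Why: Copper-assisted Williamson-type O-alkylation of a phenoxide by a tertiary propargylic chloride should take the 4-hydroxyl, which is the most acidic and the only one not hydrogen-bonded to the formyl oxygen, as in the standard 4-O-dimethylpropargylation of 2,4-dihydroxybenzaldehydes.

Step 2
Reactants: 3 2,6-dihydroxy-4-[(2-methylbut-3-yn-2-yl)oxy]benzaldehyde
Product: 4 2-hydroxy-6-(methoxymethoxy)-4-[(2-methylbut-3-yn-2-yl)oxy]benzaldehyde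
Conditions: MOMCl (1.05 equiv), i-Pr2NEt, CH2Cl2, 0 °C
Reagents that add atoms: chloromethyl methyl ether (MOMCl), COCCl
Why: Williamson-type MOM etherification of one of two equivalent hydroxyls should stop at the mono-ether because the remaining hydroxyl is then locked in a strong hydrogen bond to the formyl oxygen, as in the usual partial protection of chelated polyhydroxy aryl carbonyl compounds.

Step 3
Reactants: 4 2-hydroxy-6-(methoxymethoxy)-4-[(2-methylbut-3-yn-2-yl)oxy]benzaldehyde
Product: 7 5-hydroxy-7-(methoxymethoxy)-2,2-dimethyl-2H-chromene-6-carbaldehyde, via allenylphenol 5 (not isolated), via ortho-quinone methide 6 (not isolated)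
Conditions: o-xylene, 140 °C
Reagents that add atoms: none
Why: Aryl propargyl Claisen rearrangement to 5, 1,5-hydrogen shift to 6 and oxa-6π electrocyclisation close ring E, and the hydroxyl/formyl chelate fixes double-bond character between the ether-bearing carbon and the carbon next to the free hydroxyl, so the [3,3] shift should go to that carbon (as with 2-hydroxy-4-propargyloxy aryl carbonyl compounds) and the non-chelated oxygen should close the pyran.

Step 4
Reactants: 8 3-fluoro-4-iodophenol
Product: 9 2-fluoro-1-iodo-4-(methoxymethoxy)benzene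
Conditions: MOMCl, i-Pr2NEt, CH2Cl2, 0 °C → rt
Reagents that add atoms: chloromethyl methyl ether (MOMCl), COCCl
Why: Williamson-type MOM protection of a simple phenol, chosen because the acetal survives organometallic base, fluoride, hot Cu(OAc)2 and NaH and leaves together with the ring A acetal at the end.

Step 5
Reactants: 10 methyl (R)-glycidate; 11 trimethylsilylacetylene
Product: 13 methyl (R)-2-hydroxy-5-(trimethylsilyl)pent-4-ynoate, via lithium (trimethylsilyl)acetylide 12 (not isolated)
Conditions: 11, n-BuLi, THF, −78 °C; BF3·OEt2; then 10, −78 °C; H2O quench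
Reagents that add atoms: none
Why: Yamaguchi–Hirao alkynylation, in which the BF3-activated epoxide is opened by 12 at the unsubstituted CH2 in SN2 fashion at a temperature where the ester is not attacked, so the C2 stereocentre of the glycidate is carried over unchanged as R.

Step 6
Reactants: 13 methyl (R)-2-hydroxy-5-(trimethylsilyl)pent-4-ynoate
Product: 15 (R)-2-methyl-6-(trimethylsilyl)hex-5-yne-2,3-diol, via methyl ketone 14 (not isolated)
Conditions: MeMgBr (3.5 equiv), THF, 0 °C → rt; H2O quench
Reagents that add atoms: methylmagnesium bromide, C[Mg]Br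
Why: Double Grignard addition to the ester through ketone 14, in which the magnesium alkoxide of the α-hydroxyl forms first and suppresses enolisation, so the carbinol centre should be retained as in the conversion of lactates into 2-methylbutane-2,3-diols.

Step 7
Reactants: 15 (R)-2-methyl-6-(trimethylsilyl)hex-5-yne-2,3-diol; 9 2-fluoro-1-iodo-4-(methoxymethoxy)benzene
Product: 17 (R)-6-[2-fluoro-4-(methoxymethoxy)phenyl]-2-methylhex-5-yne-2,3-diol, via terminal alkyne 16 (not isolated)
Conditions: Bu4NF, THF, rt; then 9, PdCl2(PPh3)2 (3 mol %), CuI (5 mol %), Et3N, rt, N2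
Reagents that add atoms: none
Why: Fluoride desilylation followed in the same flask by Sonogashira coupling, in which the aryl iodide adds to zerovalent palladium at room temperature while the free diol, the aryl fluoride and the MOM ether are spectators.

Step 8
Reactants: 7 5-hydroxy-7-(methoxymethoxy)-2,2-dimethyl-2H-chromene-6-carbaldehyde; 17 (R)-6-[2-fluoro-4-(methoxymethoxy)phenyl]-2-methylhex-5-yne-2,3-diol
Product: 18 (R)-3-(2,3-dihydroxy-3-methylbutyl)-2-[2-fluoro-4-(methoxymethoxy)phenyl]-5-(methoxymethoxy)-8,8-dimethyl-4H,8H-pyrano[2,3-f]chromen-4-one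
Conditions: [Cp*RhCl2]2 (2.5 mol %), Cu(OAc)2·H2O (2.1 equiv), o-xylene, 120 °C, N2
Reagents that add atoms: none
Why: Phenoxide-directed cleavage of the formyl C–H of 7 by the trivalent rhodium species Cp*Rh(OAc)2, formed from [Cp*RhCl2]2 and Cu(OAc)2, gives a five-membered acyl rhodacycle whose Rh–acyl bond is inserted by alkyne 17. Insertion joins the acyl carbon to the CH2-bearing alkyne carbon (C3–C4) and leaves the aryl-bearing carbon on rhodium; C–O reductive elimination from the seven-membered oxa-rhodacycle then forms O1–C2 and Cu(OAc)2 returns monovalent rhodium to the trivalent state. The closest known reaction is the rhodium-catalysed oxidative coupling of salicylaldehydes with internal alkynes to 2,3-disubstituted chromones, in which aryl alkyl alkynes give 2-aryl-3-alkyl products. Ring C closes as a six-membered pyranone in a formal (4+2) oxidative annulation, the ring-closing event being the C–O reductive elimination. No stereocentre is formed, and the carbinol centre of 17 lies outside all bond changes. The step needs insertion regioselectivity and a defined O1: the first rests on the preference of rhodium for the aryl-substituted alkyne carbon, the second on 7 having a single free ortho hydroxyl (the other ortho oxygen is a MOM ether), and the hindered chromene alkene should not compete with the alkyne.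

Step 9
Reactants: 18 (R)-3-(2,3-dihydroxy-3-methylbutyl)-2-[2-fluoro-4-(methoxymethoxy)phenyl]-5-(methoxymethoxy)-8,8-dimethyl-4H,8H-pyrano[2,3-f]chromen-4-one
Product: 19 5,4′-bis(methoxymethyl) ether of 20 (ring D closed, R)
Conditions: NaH (1.5 equiv), DMF, 0 → 50 °C
Reagents that add atoms: none
Why: Intramolecular SNAr (addition–elimination) of the secondary alkoxide on the 2′-fluoride, which is activated by the ortho chromone C2 acting as a vinylogous acyl group that carries the Meisenheimer charge onto the C4 carbonyl; seven-membered closure should win over the hindered tertiary alkoxide (eight-membered) and over 5-endo addition to C2, and the C–O bond at the stereocentre is untouched so R is kept.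

Step 10
Reactants: 19 5,4′-bis(methoxymethyl) ether of 20
Product: 20 CNP0329736.1
Conditions: 2 M HCl, MeOH/THF, 45 °C
Reagents that add atoms: none
Why: Acid-catalysed acetal exchange with methanol removes both MOM groups, the peri 5-O acetal fastest with help from the carbonyl, and dilute acid at this temperature should leave the 2,2-dimethylchromene, the ring D aryl alkyl ether and the tertiary alcohol intact.

**Compound list**

1 | 2,4,6-trihydroxybenzaldehyde | O=Cc1c(O)cc(O)cc1O | starting material
2 | 3-chloro-3-methylbut-1-yne | C#CC(C)(C)Cl | starting material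
3 | 2,6-dihydroxy-4-[(2-methylbut-3-yn-2-yl)oxy]benzaldehyde | O=Cc1c(O)cc(OC(C)(C)C#C)cc1O | intermediate
4 | 2-hydroxy-6-(methoxymethoxy)-4-[(2-methylbut-3-yn-2-yl)oxy]benzaldehyde | O=Cc1c(O)cc(OC(C)(C)C#C)cc1OCOC | intermediate
5 | 2,4-dihydroxy-6-(methoxymethoxy)-3-(3-methylbuta-1,2-dien-1-yl)benzaldehyde (allenylphenol) | O=Cc1c(O)c(C=C=C(C)C)c(O)cc1OCOC | intermediate
6 | 2-hydroxy-6-(methoxymethoxy)-3-(3-methylbut-2-en-1-ylidene)-4-oxocyclohexa-1,5-diene-1-carbaldehyde (ortho-quinone methide) | O=CC1=C(O)C(=CC=C(C)C)C(=O)C=C1OCOC | intermediate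
7 | 5-hydroxy-7-(methoxymethoxy)-2,2-dimethyl-2H-chromene-6-carbaldehyde | O=Cc1c(O)c2C=CC(C)(C)Oc2cc1OCOC | intermediate
8 | 3-fluoro-4-iodophenol | Oc1ccc(I)c(F)c1 | starting material
9 | 2-fluoro-1-iodo-4-(methoxymethoxy)benzene | COCOc1ccc(I)c(F)c1 | intermediate
10 | methyl (R)-glycidate | COC(=O)[C@H]1CO1 | starting material
11 | trimethylsilylacetylene | C#C[Si](C)(C)C | starting material
12 | lithium (trimethylsilyl)acetylide | [Li]C#C[Si](C)(C)C | intermediate
13 | methyl (R)-2-hydroxy-5-(trimethylsilyl)pent-4-ynoate | COC(=O)[C@H](O)CC#C[Si](C)(C)C | intermediate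
14 | (R)-3-hydroxy-6-(trimethylsilyl)hex-5-yn-2-one | CC(=O)[C@H](O)CC#C[Si](C)(C)C | intermediate
15 | (R)-2-methyl-6-(trimethylsilyl)hex-5-yne-2,3-diol | CC(C)(O)[C@H](O)CC#C[Si](C)(C)C | intermediate
16 | (R)-2-methylhex-5-yne-2,3-diol | CC(C)(O)[C@H](O)CC#C | intermediate
17 | (R)-6-[2-fluoro-4-(methoxymethoxy)phenyl]-2-methylhex-5-yne-2,3-diol | CC(C)(O)[C@H](O)CC#Cc1ccc(OCOC)cc1F | intermediate
18 | (R)-3-(2,3-dihydroxy-3-methylbutyl)-2-[2-fluoro-4-(methoxymethoxy)phenyl]-5-(methoxymethoxy)-8,8-dimethyl-4H,8H-pyrano[2,3-f]chromen-4-one | CC(C)(O)[C@H](O)Cc1c(-c2ccc(OCOC)cc2F)oc2c3C=CC(C)(C)Oc3cc(OCOC)c2c1=O | intermediate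
19 | 5,4′-bis(methoxymethyl) ether of 20: flavone with 5- and 4′-OMOM, 2,2-dimethyl-2H-pyran on C7/C8 (O on C7) and the (R)-configured C3–CH2–CH[C(CH3)2OH]–O–C2′ oxepine bridge | CC1(C)C=Cc2c(cc(OCOC)c3c(=O)c4c(oc23)-c2ccc(OCOC)cc2O[C@@H](C(C)(C)O)C4)O1 | intermediate
20 | CNP0329736.1: 5,4′-dihydroxyflavone with a 2,2-dimethyl-2H-pyran on C7/C8 (O on C7) and an (R)-configured C3–CH2–CH[C(CH3)2OH]–O–C2′ oxepine bridge | CC1(C)C=Cc2c(cc(O)c3c(=O)c4c(oc23)-c2ccc(O)cc2O[C@@H](C(C)(C)O)C4)O1 | target

**Totals and risks**

Total step count: 10. Longest linear sequence: 6 steps (10 → 13 → 15 → 17 → 18 → 19 → 20; the arm from 1 through 3, 4 and 7 is equally long).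

Steps most likely to fail:

1. Step 8. The free homopropargylic hydroxyl may coordinate rhodium and erode or reverse the regiochemistry of alkyne insertion, it may cyclise onto the alkyne under hot Cu(OAc)2, and the acyl rhodacycle may lose CO before insertion. The fallback masks the diol and sets out from 17. Treatment with 1,1′-carbonyldiimidazole and catalytic 4-dimethylaminopyridine in CH2Cl2 at 40 °C should give the cyclic carbonate (R)-4-{3-[2-fluoro-4-(methoxymethoxy)phenyl]prop-2-yn-1-yl}-5,5-dimethyl-1,3-dioxolan-2-one F1. Annulation of F1 with 7 under the conditions of step 8 should give the carbonate-protected chromone (R)-3-[(5,5-dimethyl-2-oxo-1,3-dioxolan-4-yl)methyl]-2-[2-fluoro-4-(methoxymethoxy)phenyl]-5-(methoxymethoxy)-8,8-dimethyl-4H,8H-pyrano[2,3-f]chromen-4-one F2. Methanolysis with K2CO3 in MeOH at rt, which leaves the MOM ethers untouched, returns the route to 18.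

2. Step 9. Activation of the fluoride by the twisted chromone may be too weak for seven-membered closure, so that base-induced opening of the pyranone competes. The fallback replaces SNAr by copper-catalysed O-arylation of a bromide and sets out from 15 and 7. Commercial 3-bromo-4-iodophenol F3 is protected as in step 4 to 2-bromo-1-iodo-4-(methoxymethoxy)benzene F4. F4 is coupled with 15 as in step 7, the iodide reacting selectively, to give (R)-6-[2-bromo-4-(methoxymethoxy)phenyl]-2-methylhex-5-yne-2,3-diol F5. F5 is annulated with 7 as in step 8 to (R)-2-[2-bromo-4-(methoxymethoxy)phenyl]-3-(2,3-dihydroxy-3-methylbutyl)-5-(methoxymethoxy)-8,8-dimethyl-4H,8H-pyrano[2,3-f]chromen-4-one F6. Ullmann-type intramolecular etherification (CuI, 3,4,7,8-tetramethyl-1,10-phenanthroline, Cs2CO3, toluene, 110 °C) then closes ring D and returns the route to 19.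

3. Step 3. The [3,3] shift may go partly to the carbon next to the MOM ether, which would place the free hydroxyl away from the ring-fusion carbon and lead to the linear pyranoflavone series. The fallback moves regiocontrol from chelation to symmetry and sets out from 3. Heating 3 itself in o-xylene at 140 °C can give only one chromene, 5,7-dihydroxy-2,2-dimethyl-2H-chromene-6-carbaldehyde F7. MOMCl (1.0 equiv) with i-Pr2NEt in CH2Cl2 at −20 °C should then etherify the less hindered 7-hydroxyl, flanked by C8–H, and leave the hydroxyl next to the pyran ring carbon free, returning the route to 7.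

**Further compounds**

F1 | step 8 | (R)-4-{3-[2-fluoro-4-(methoxymethoxy)phenyl]prop-2-yn-1-yl}-5,5-dimethyl-1,3-dioxolan-2-one | CC1(C)OC(=O)O[C@@H]1CC#Cc1ccc(OCOC)cc1F
F2 | step 8 | (R)-3-[(5,5-dimethyl-2-oxo-1,3-dioxolan-4-yl)methyl]-2-[2-fluoro-4-(methoxymethoxy)phenyl]-5-(methoxymethoxy)-8,8-dimethyl-4H,8H-pyrano[2,3-f]chromen-4-one | CC1(C)OC(=O)O[C@@H]1Cc1c(-c2ccc(OCOC)cc2F)oc2c3C=CC(C)(C)Oc3cc(OCOC)c2c1=O
F3 | step 9 | 3-bromo-4-iodophenol | Oc1ccc(I)c(Br)c1
F4 | step 9 | 2-bromo-1-iodo-4-(methoxymethoxy)benzene | COCOc1ccc(I)c(Br)c1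
F5 | step 9 | (R)-6-[2-bromo-4-(methoxymethoxy)phenyl]-2-methylhex-5-yne-2,3-diol | CC(C)(O)[C@H](O)CC#Cc1ccc(OCOC)cc1Br
F6 | step 9 | (R)-2-[2-bromo-4-(methoxymethoxy)phenyl]-3-(2,3-dihydroxy-3-methylbutyl)-5-(methoxymethoxy)-8,8-dimethyl-4H,8H-pyrano[2,3-f]chromen-4-one | CC(C)(O)[C@H](O)Cc1c(-c2ccc(OCOC)cc2Br)oc2c3C=CC(C)(C)Oc3cc(OCOC)c2c1=O
F7 | step 3 | 5,7-dihydroxy-2,2-dimethyl-2H-chromene-6-carbaldehyde | O=Cc1c(O)cc2OC(C)(C)C=Cc2c1O
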